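## Retrosynthetic overview

1. Target ⇐ global desilylation and double Lindlar semihydrogenation of a 42-membered 2-ynoate/38-yne macrolactone. The only ring is closed late, by C1(=O)–O41 ester formation (macrolactonization of the seco ynoic acid).
2. Seco acid ⇐ C3–C4 Sonogashira coupling with propiolic acid and C37–C38 acetylide alkylation, joining a C4–C37 iodide to a C38–C50 alkynol.
3. C4–C37 ⇐ Ipc-boron syn-aldol (C18–C19) of a C4–C18 ethyl ketone with a C19–C37 (Z)-enal, then 1,3-anti reduction (C17).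
4. Both polyol chains ⇐ 2-silyl-1,3-dithiane anion-relay couplings of epichlorohydrin-derived epoxides. The dithianes become ketones (C9, C13, C17; hydroxyl-directed anti reductions) or CH2 (C25, C29).
5. C38–C50 ⇐ (R)-propylene oxide, syn-crotylation (C42, C43), catalyst-controlled terminal epoxidation (C41–O, new method), acetylide opening.

Assumption: the SMILES is read literally, i.e. 2Z,4Z,20Z,38Z and 7S,9R,11S,13R,15S,17R,18R,19S,23R,27R,31R,41S,42S,43R,49R, with carbons numbered C1 (lactone carbonyl) to C50 along the chain.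

Abbreviations: TBS = tert-butyldimethylsilyl, TIPS = triisopropylsilyl, Ipc = isopinocampheyl. "As in 66" means the same spatial arrangement as at that carbon of the target.

## Route

### Linchpin reagent and C4–C18 ketone

Step 1
Reactants: 1 (S)-epichlorohydrin
Product: 3 (2S)-2-allyloxirane, via magnesium chlorohydrin alkoxide 2 (not isolated)
Conditions: CH2=CHMgBr, CuI (5 mol %), THF, −40 → −20 °C; then powdered NaOH, Et2O, rt
Reagents that add atoms: vinylmagnesium bromide, C=C[Mg]Br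
Why: Cu-catalysed Grignard opening at the epoxide CH2 followed by base-induced closure of the chlorohydrin (epichlorohydrin bis-electrophile tactic) never touches the C–O bond of the stereocentre, so the chirality of 1 becomes C7.

Step 2
Reactants: 4 2-(tert-butyldimethylsilyl)-1,3-dithiane
Product: 5 2-lithio-2-(tert-butyldimethylsilyl)-1,3-dithiane (titrated Et2O stock solution)
Conditions: t-BuLi (1.05 equiv), Et2O, −78 → −45 °C, 1 h; kept under argon at −78 °C
Reagents that add atoms: tert-butyllithium, [Li]C(C)(C)C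
Why: Corey–Seebach deprotonation of the C2–H acidified by two sulfurs and silicon gives the linchpin anion, made once on the scale that the four anion-relay couplings (steps 3, 5, 12 and 15) need and titrated (D2O quench of an aliquot) before each use.

Step 3
Reactants: 5 2-lithio-2-(tert-butyldimethylsilyl)-1,3-dithiane; 3 (2S)-2-allyloxirane; 1 (S)-epichlorohydrin
Product: 9 2-[(2S)-2-(TBSO)pent-4-enyl]-2-{[(2S)-oxiran-2-yl]methyl}-1,3-dithiane, via lithium alkoxide adduct 6 (not isolated), via Brook-shifted lithiodithiane 7 (not isolated), via chlorohydrin alkoxide 8 (not isolated)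
Conditions: 5 (Et2O solution), 3, −78 → −25 °C; then HMPA, 1, THF, −78 °C → rt
Reagents that add atoms: none
Why: Three-component anion-relay (linchpin) coupling: 5 opens 3 at CH2, HMPA triggers the 1,4-Brook shift that silylates O7 and regenerates a dithiane anion, which opens 1 at its epoxide CH2 before the alkoxide closes onto CH2Cl, so C7 and C11 are both taken from epoxides.

Step 4
Reactants: 10 1,3-dithiane; 11 (R)-epichlorohydrin
Product: 16 2-ethyl-2-{[(2R)-oxiran-2-yl]methyl}-1,3-dithiane, via 2-lithio-1,3-dithiane 12 (not isolated), via 2-ethyl-1,3-dithiane 13 (not isolated), via 2-ethyl-2-lithio-1,3-dithiane 14 (not isolated), via chlorohydrin alkoxide 15 (not isolated)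
Conditions: n-BuLi, THF, −30 °C; EtI; n-BuLi, −30 °C; 11, −78 °C → rt
Reagents that add atoms: iodoethane, CCI
Why: Two successive Corey–Seebach alkylations (EtI, then epoxide-terminus opening of 11 and ring closure) give the masked ethyl ketone C17/C18 carrying C15 from 11.

Step 5
Reactants: 5 2-lithio-2-(tert-butyldimethylsilyl)-1,3-dithiane; 16 ethyl dithiane epoxide; 9 C5–C12 epoxide
Product: 19 C5–C18 tris-dithiane alcohol (11-OH free; 7,15-bis-OTBS), via lithium alkoxide adduct 17 (not isolated), via Brook-shifted lithiodithiane 18 (not isolated)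
Conditions: 5 (Et2O solution), 16, −78 → −25 °C; then HMPA, 9, THF, −78 → 0 °C; aq. NH4Cl
Reagents that add atoms: none
Why: Second anion-relay coupling; adding 16 first puts the migrating TBS on O15 and leaves O11 free, exactly the hydroxyl needed to direct the two reductions of step 7.

Step 6
Reactants: 19 tris-dithiane alcohol
Product: 20 C5–C18 9,13,17-triketone (11-OH; 7,15-bis-OTBS)
Conditions: MeI, CaCO3, MeCN/H2O (9:1), 45 °C
Reagents that add atoms: water, O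
Why: Alkylative dithiane hydrolysis (S-methylation, then hydrolysis of the sulfonium, CaCO3 buffer) unmasks all three ketones under near-neutral conditions that spare the alkene, the TBS ethers and the β-hydroxy ketone.

Step 7
Reactants: 20 triketone
Product: 21 C5–C18 9,11,13-triol 17-ketone (all-anti triol)
Conditions: Me4NBH(OAc)3, MeCN/AcOH (1:1), −30 → −20 °C
Reagents that add atoms: none
Why: Evans–Saksena reduction: O11 binds boron and delivers hydride intramolecularly through a chair transition state to both β-ketones, setting C9 and C13 1,3-anti to C11, while the C17 ketone (no free β-OH) is not reduced.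

Step 8
Reactants: 21 triol ketone
Product: 22 pentakis-TBS C5–C18 ethyl ketone (terminal alkene)
Conditions: TBSOTf, 2,6-lutidine, CH2Cl2, −78 → −20 °C
Reagents that add atoms: tert-butyldimethylsilyl triflate, CC(C)(C)[Si](C)(C)OS(=O)(=O)C(F)(F)F
Why: Standard silylation of the three secondary alcohols; at low temperature the ketone is not enolised.

Step 9
Reactants: 22 alkene ketone
Product: 23 C5 aldehyde (pentakis-TBS keto aldehyde)
Conditions: O3, CH2Cl2/MeOH, −78 °C; then PPh3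
Reagents that add atoms: ozone, [O-][O+]=O
Why: Ozonolysis of the only C=C in the molecule with reductive work-up gives the C5 aldehyde; ketone and silyl ethers are inert.

Step 10
Reactants: 23 keto aldehyde
Product: 24 C4–C18 (Z)-vinyl iodide ethyl ketone
Conditions: EtPPh3I, n-BuLi, THF; I2, −78 °C; NaN(SiMe3)2, −20 °C; then 23, −78 → −20 °C
Reagents that add atoms: ethyltriphenylphosphonium iodide, CC[P+](c1ccccc1)(c1ccccc1)c1ccccc1.[I-]; iodine, II
Why: Stork–Zhao-type Wittig olefination with the α-iodoethylidene ylide reacts at the aldehyde (not the ketone) through the kinetic cis-oxaphosphetane and gives the (Z)-2-iodo-2-alkene, fixing the C4=C5 geometry and leaving iodine as the handle for C3.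

### C19–C37 enal

Step 11
Reactants: 25 1-bromo-5-chloropentane; 11 (R)-epichlorohydrin
Product: 28 (2R)-2-(6-chlorohexyl)oxirane, via Grignard reagent 26 (not isolated), via magnesium chlorohydrin alkoxide 27 (not isolated)
Conditions: Mg, THF; CuI (5 mol %), 11, −40 → 0 °C; then aq. NaOH, rt
Reagents that add atoms: none
Why: Mg inserts only into C–Br, and the Cu-catalysed opening/ring-closure sequence of step 1 transfers the chirality of 11 to C31 while keeping a primary chloride at C37.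

Step 12
Reactants: 5 2-lithio-2-(tert-butyldimethylsilyl)-1,3-dithiane; 28 chlorohexyl oxirane; 11 (R)-epichlorohydrin
Product: 32 2-[(2R)-2-(TBSO)-8-chlorooctyl]-2-{[(2R)-oxiran-2-yl]methyl}-1,3-dithiane, via lithium alkoxide adduct 29 (not isolated), via Brook-shifted lithiodithiane 30 (not isolated), via chlorohydrin alkoxide 31 (not isolated)
Conditions: 5 (Et2O solution), 28, −78 → −25 °C; then HMPA, 11, THF, −78 °C → rt
Reagents that add atoms: none
Why: Anion-relay coupling as in step 3 (C31 from 28, C27 from 11); at these temperatures the dithiane anions open epoxides far faster than they displace a remote primary chloride.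

Step 13
Reactants: 33 4,4-diethoxybut-1-ene
Product: 34 rac-2-(2,2-diethoxyethyl)oxirane
Conditions: mCPBA, NaHCO3, CH2Cl2, 0 °C → rt
Reagents that add atoms: 3-chloroperbenzoic acid, OOC(=O)c1cccc(Cl)c1
Why: Prilezhaev epoxidation of the terminal alkene; the bicarbonate buffer protects the acetal.

Step 14
Reactants: 34 racemic epoxide
Product: 35 (2S)-2-(2,2-diethoxyethyl)oxirane
Conditions: (S,S)-(salen)Co(OAc) [salen = N,N′-bis(3,5-di-tert-butylsalicylidene)cyclohexane-1,2-diamine dianion; trivalent cobalt] (0.5 mol %), H2O (0.55 equiv), THF, 0 °C → rt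
Reagents that add atoms: none
Why: Jacobsen hydrolytic kinetic resolution: the (S,S)-catalyst hydrolyses the (R)-epoxide and leaves the (S)-epoxide (>99% ee), which supplies C23.

Step 15
Reactants: 5 2-lithio-2-(tert-butyldimethylsilyl)-1,3-dithiane; 32 C26–C37 epoxide; 35 acetal epoxide
Product: 39 C21–C37 bis-dithiane (23,27,31-tris-OTBS; C21 diethyl acetal; C37 chloride), via lithium alkoxide adduct 36 (not isolated), via Brook-shifted lithiodithiane 37 (not isolated), via lithium alkoxide 38 (not isolated)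
Conditions: 5 (Et2O solution), 32, −78 → −25 °C; then HMPA, 35, THF, −78 → 0 °C; then TBSCl, −78 °C → rt
Reagents that add atoms: tert-butyldimethylsilyl chloride, CC(C)(C)[Si](C)(C)Cl
Why: Third anion-relay coupling joins the three epoxide-derived carbinols C23, C27 and C31 through the C25 linchpin, and the final alkoxide is silylated in the same flask (HMPA-assisted).

Step 16
Reactants: 39 bis-dithiane
Product: 40 C21–C37 acetal chloride (C25 and C29 now CH2)
Conditions: Raney Ni (W-2), EtOH, rt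
Reagents that add atoms: none
Why: Mozingo-type hydrogenolytic desulfurisation converts both linchpin carbons into CH2; it is run before any C=C or C≡C is present, and acetal, silyl ethers and the unactivated alkyl chloride are tolerated.

Step 17
Reactants: 40 chloride
Product: 41 C21–C37 acetal iodide
Conditions: NaI, NaHCO3, acetone, reflux
Reagents that add atoms: sodium iodide, [Na+].[I-]
Why: Finkelstein exchange turns the carried-through chloride into the iodide needed for the later acetylide alkylation.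

Step 18
Reactants: 41 acetal iodide
Product: 42 C21 aldehyde (23,27,31-tris-OTBS; C37 iodide)
Conditions: PPTS (cat.), acetone/H2O (10:1), 50 °C
Reagents that add atoms: water, O
Why: Mild acid-catalysed acetal hydrolysis (transacetalisation to acetone) frees the aldehyde without touching secondary TBS ethers.

Step 19
Reactants: 42 aldehyde
Product: 43 ethyl (Z)-2-methyl-enoate (C19–C37)
Conditions: KN(SiMe3)2, 18-crown-6, THF, −78 °C
Reagents that add atoms: ethyl 2-[bis(2,2,2-trifluoroethoxy)phosphoryl]propanoate, CCOC(=O)C(C)P(=O)(OCC(F)(F)F)OCC(F)(F)F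
Why: Still–Gennari olefination: fast, irreversible elimination from the kinetic adduct of the electron-poor phosphonate gives the (Z)-trisubstituted enoate, setting the C20=C21 geometry.

Step 20
Reactants: 43 (Z)-enoate
Product: 44 (Z)-allylic alcohol (C19–C37)
Conditions: i-Bu2AlH, CH2Cl2, −78 °C
Reagents that add atoms: none
Why: 1,2-Reduction of the enoate to the allylic alcohol; the alkyl iodide and silyl ethers do not react at −78 °C.

Step 21
Reactants: 44 allylic alcohol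
Product: 45 (Z)-enal (C19–C37; C37 iodide)
Conditions: MnO2, CH2Cl2, rt
Reagents that add atoms: none
Why: Selective allylic oxidation on the MnO2 surface under neutral conditions keeps the Z geometry; the enal is used at once.

### C38–C50 alkynol

Step 22
Reactants: 46 6-bromohex-1-ene; 47 (R)-propylene oxide
Product: 49 (2R)-non-8-en-2-ol, via Grignard reagent 48 (not isolated)
Conditions: Mg, THF; CuI (10 mol %), 47, −30 → 0 °C
Reagents that add atoms: none
Why: Cu-catalysed Grignard opening at the CH2 of the epoxide keeps the configuration of 47, which becomes C49.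

Step 23
Reactants: 49 nonenol
Product: 50 (2R)-2-(TBSO)non-8-ene
Conditions: TBSCl, imidazole, DMF, rt
Reagents that add atoms: tert-butyldimethylsilyl chloride, CC(C)(C)[Si](C)(C)Cl
Why: Routine silyl protection of the secondary alcohol.

Step 24
Reactants: 50 silyl ether
Product: 51 (7R)-7-(TBSO)octanal
Conditions: O3, CH2Cl2/MeOH, −78 °C; then PPh3
Reagents that add atoms: ozone, [O-][O+]=O
Why: Ozonolysis with reductive work-up gives the C43 aldehyde.

Step 25
Reactants: 51 aldehyde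
Product: 52 (3R,4R,10R)-10-(TBSO)-3-methylundec-1-en-4-ol
Conditions: cis-but-2-ene, KOt-Bu, n-BuLi, THF, −78 → −45 °C; (−)-Ipc2BOMe, −78 °C; BF3·OEt2; 51, −78 °C; then NaOH, H2O2
Reagents that add atoms: (−)-B-[(Z)-but-2-enyl]diisopinocampheylborane (made in the flask from cis-but-2-ene), C/C=C\CB([C@@H]1C[C@@H]2C[C@H]([C@H]1C)C2(C)C)[C@@H]1C[C@@H]2C[C@H]([C@H]1C)C2(C)C
Why: Brown crotylboration: the (Z)-crotylborane reacts through a closed chair transition state (syn product) and the Ipc ligands from (+)-α-pinene direct attack to the Si face of the aldehyde, setting C43 and C42 as in 66.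

Step 26
Reactants: 52 homoallylic alcohol
Product: 53 (3R,4R,10R)-10-(TBSO)-3-methyl-4-(TIPSO)undec-1-ene
Conditions: TIPSOTf, 2,6-lutidine, CH2Cl2, 0 °C → rt
Reagents that add atoms: triisopropylsilyl triflate, CC(C)[Si](C(C)C)(C(C)C)OS(=O)(=O)C(F)(F)F
Why: TIPS rather than TBS on O43 blocks 1,3 O→O silyl migration to the C41 alkoxide that is generated in steps 28 and 32.

Step 27
Reactants: 53 terminal alkene
Product: 54 (2R)-2-[(2R,3R,9R)-9-(TBSO)-3-(TIPSO)decan-2-yl]oxirane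
Conditions: [Ti(μ-O)(L)]2 (5 mol %; L = dianion of the 3,3′-diphenyl salalen built on cis-cyclohexane-1,2-diamine, the enantiomer that turns 1-octene into (R)-1,2-epoxyoctane), 30% aq. H2O2 (1.5 equiv), CH2Cl2, rt
Reagents that add atoms: hydrogen peroxide, OO
Why: Proposed new method: catalyst-controlled epoxidation of an acyclic α-stereogenic β-silyloxy 1-alkene with a tetravalent-titanium salalen/H2O2 system, a substrate class on which this catalysis has not been shown; the di-μ-oxo dimer is opened by H2O2 to a monomeric Ti(η2-hydroperoxo) species whose ligand N–H hydrogen-bonds the peroxide, the monosubstituted olefin approaches with only its CH2 terminus inside the chiral pocket so the ligand (not the C42 centre, which sits outside in its allylic-strain-minimised conformation) selects the face that gives the (R)-oxirane, and the concerted electrophilic O-transfer forms the C41–O bond with the C41 configuration of 66; the closest known reaction type is the Katsuki–Berkessel titanium salalen epoxidation of simple unconjugated terminal olefins (1-octene, vinylcyclohexane).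

Step 28
Reactants: 54 epoxide
Product: 55 (4S,5R,6R,12R)-12-(TBSO)-5-methyl-6-(TIPSO)tridec-1-yn-4-ol
Conditions: LiC≡CH·H2NCH2CH2NH2, DMSO, rt
Reagents that add atoms: lithium acetylide ethylenediamine complex, [Li]C#C.NCCN
Why: SN2 opening of the terminal epoxide at C40 by acetylide leaves C41 untouched and reveals the C41 hydroxyl as the only free OH of this fragment.

### Union and endgame

Step 29
Reactants: 24 vinyl iodide ethyl ketone; 45 (Z)-enal
Product: 57 C4–C37 syn-aldol adduct (17-ketone; 19-OH), via enol borinate 56 (not isolated)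
Conditions: (−)-Ipc2BOTf, i-Pr2NEt, CH2Cl2, −78 °C; 45, −78 → −20 °C; then H2O2, pH 7 buffer, MeOH
Reagents that add atoms: none
Why: Paterson Ipc-boron aldol: regioselective enolisation on the ethyl side gives the (Z)-enol borinate, which reacts through a Zimmerman–Traxler chair (18,19-syn) while the Ipc ligands steer attack to the Si face of the enal, setting C18 and C19 as in 66 and overriding the weak bias of the remote C15 centre.

Step 30
Reactants: 57 aldol adduct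
Product: 58 C4–C37 17,19-anti diol
Conditions: Me4NBH(OAc)3, MeCN/AcOH (1:1), −30 °C
Reagents that add atoms: none
Why: Evans–Saksena reduction directed by O19 delivers hydride intramolecularly and sets C17 1,3-anti to C19, completing the anti,syn C17–C19 triad.

Step 31
Reactants: 58 diol
Product: 59 C4–C37 decakis-TBS bis-iodide (vinyl iodide at C4; alkyl iodide at C37)
Conditions: TBSOTf, 2,6-lutidine, CH2Cl2, 0 °C
Reagents that add atoms: tert-butyldimethylsilyl triflate, CC(C)(C)[Si](C)(C)OS(=O)(=O)C(F)(F)F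
Why: Silylation of both new hydroxyls makes O41 the only free hydroxyl after the next step.

Step 32
Reactants: 59 bis-iodide; 55 alkynol
Product: 61 C4–C50 seco alcohol (41-OH; C4 vinyl iodide; C38≡C39), via dilithio alkynol 60 (not isolated)
Conditions: 55 (2.5 equiv), n-BuLi (5 equiv), THF, −78 → 0 °C; then DMPU, 59, −20 °C → rt
Reagents that add atoms: none
Why: C-Alkylation of the lithium acetylide/alkoxide dianion by the primary iodide (the vinyl iodide is inert to acetylide and no free butyllithium is present) forms C37–C38 and leaves O41 free.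

Step 33
Reactants: 61 seco alcohol
Product: 62 seco 2-ynoic acid (C1–C50; 41-OH)
Conditions: propiolic acid, PdCl2(PPh3)2 (5 mol %), Ph2P(CH2)4PPh2 (10 mol %), DBU, DMSO, rt
Reagents that add atoms: propiolic acid, C#CC(=O)O
Why: Copper-free Sonogashira coupling of the DBU propiolate with retention of the (Z)-iodide geometry installs C1–C3 in one step; the enynoate has no propargylic hydrogen and cannot isomerise.

Step 34
Reactants: 62 seco acid
Product: 64 42-membered 2,38-diyne macrolactone (fully silylated), via mixed anhydride 63 (not isolated)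
Conditions: 2,4,6-Cl3C6H2COCl, Et3N, THF, rt; then slow addition to DMAP, toluene, 40 °C (0.5 mM)
Reagents that add atoms: none
Why: Yamaguchi macrolactonization closes the ring by C1–O41 bond formation: O41 is the only free hydroxyl, and the 2-ynoyl unit has no double-bond geometry to lose during acyl activation.

Step 35
Reactants: 64 diyne macrolactone
Product: 65 silylated macrolide (2Z,4Z,20Z,38Z)
Conditions: H2 (1 atm), Pd/CaCO3 poisoned with Pb(OAc)2, quinoline, EtOAc/hexane, rt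
Reagents that add atoms: none
Why: Lindlar syn-semihydrogenation of both alkynes gives the 2Z and 38Z alkenes; the trisubstituted alkenes are not reduced.

Step 36
Reactants: 65 silylated macrolide
Product: 66 CNP0392687.2
Conditions: HF·pyridine, pyridine, THF, 0 °C → rt
Reagents that add atoms: none
Why: Buffered acidic fluoride removes the eleven TBS ethers and the TIPS ether without the acyl migration or dienoate isomerisation that basic fluoride could cause.

## Compound list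

1 | (S)-epichlorohydrin, (2S)-2-(chloromethyl)oxirane | ClC[C@@H]1CO1 | starting material
2 | bromomagnesium (2S)-1-chloropent-4-en-2-olate | C=CC[C@H](O[Mg]Br)CCl | intermediate
3 | (2S)-2-allyloxirane | C=CC[C@H]1CO1 | intermediate
4 | 2-(tert-butyldimethylsilyl)-1,3-dithiane | CC(C)(C)[Si](C)(C)C1SCCCS1 | starting material
5 | 2-lithio-2-(tert-butyldimethylsilyl)-1,3-dithiane (titrated Et2O stock solution) | [Li]C1(SCCCS1)[Si](C)(C)C(C)(C)C | intermediate
6 | lithium (2S)-1-[2-(TBS)-1,3-dithian-2-yl]pent-4-en-2-olate | C=CC[C@H](O[Li])CC1(SCCCS1)[Si](C)(C)C(C)(C)C | intermediate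
7 | 2-lithio-2-[(2S)-2-(TBSO)pent-4-enyl]-1,3-dithiane | C=CC[C@H](O[Si](C)(C)C(C)(C)C)CC1([Li])SCCCS1 | intermediate
8 | lithium (2S)-1-chloro-3-{2-[(2S)-2-(TBSO)pent-4-enyl]-1,3-dithian-2-yl}propan-2-olate | C=CC[C@H](O[Si](C)(C)C(C)(C)C)CC1(SCCCS1)C[C@H](O[Li])CCl | intermediate
9 | 2-[(2S)-2-(TBSO)pent-4-enyl]-2-{[(2S)-oxiran-2-yl]methyl}-1,3-dithiane (C5–C12; C9 dithiane; C11–C12 epoxide) | C=CC[C@H](O[Si](C)(C)C(C)(C)C)CC1(SCCCS1)C[C@H]2CO2 | intermediate
10 | 1,3-dithiane | C1CSCSC1 | starting material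
11 | (R)-epichlorohydrin, (2R)-2-(chloromethyl)oxirane | ClC[C@H]1CO1 | starting material
12 | 2-lithio-1,3-dithiane | [Li]C1SCCCS1 | intermediate
13 | 2-ethyl-1,3-dithiane | CCC1SCCCS1 | intermediate
14 | 2-ethyl-2-lithio-1,3-dithiane | CCC1([Li])SCCCS1 | intermediate
15 | lithium (2R)-1-chloro-3-(2-ethyl-1,3-dithian-2-yl)propan-2-olate | CCC1(SCCCS1)C[C@@H](O[Li])CCl | intermediate
16 | 2-ethyl-2-{[(2R)-oxiran-2-yl]methyl}-1,3-dithiane (C14–C18; C17 dithiane) | CCC1(SCCCS1)C[C@@H]2CO2 | intermediate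
17 | lithium alkoxide from 5 and 16 (C15–OLi; C13 silyl dithiane) | CCC1(SCCCS1)C[C@@H](O[Li])CC2(SCCCS2)[Si](C)(C)C(C)(C)C | intermediate
18 | C13 lithiodithiane after Brook shift (15-OTBS) | CCC1(SCCCS1)C[C@@H](O[Si](C)(C)C(C)(C)C)CC2([Li])SCCCS2 | intermediate
19 | C5–C18 tris-dithiane alcohol: terminal alkene, 7-OTBS, dithianes at C9, C13 and C17 (C17 bearing ethyl), free 11-OH, 15-OTBS; C7, C11, C15 as in 66 | C=CC[C@H](O[Si](C)(C)C(C)(C)C)CC1(SCCCS1)C[C@H](O)CC2(SCCCS2)C[C@H](O[Si](C)(C)C(C)(C)C)CC3(CC)SCCCS3 | intermediate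
20 | C5–C18 9,13,17-triketone (11-OH; 7,15-bis-OTBS) | C=CC[C@H](O[Si](C)(C)C(C)(C)C)CC(=O)C[C@H](O)CC(=O)C[C@H](O[Si](C)(C)C(C)(C)C)CC(=O)CC | intermediate
21 | C5–C18 9,11,13-triol 17-ketone (C7–C15 all-anti as in 66) | C=CC[C@H](O[Si](C)(C)C(C)(C)C)C[C@@H](O)C[C@H](O)C[C@@H](O)C[C@H](O[Si](C)(C)C(C)(C)C)CC(=O)CC | intermediate
22 | pentakis-TBS C5–C18 ethyl ketone with terminal alkene | C=CC[C@H](O[Si](C)(C)C(C)(C)C)C[C@@H](O[Si](C)(C)C(C)(C)C)C[C@H](O[Si](C)(C)C(C)(C)C)C[C@@H](O[Si](C)(C)C(C)(C)C)C[C@H](O[Si](C)(C)C(C)(C)C)CC(=O)CC | intermediate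
23 | pentakis-TBS C5 aldehyde C17 ketone | O=CC[C@H](O[Si](C)(C)C(C)(C)C)C[C@@H](O[Si](C)(C)C(C)(C)C)C[C@H](O[Si](C)(C)C(C)(C)C)C[C@@H](O[Si](C)(C)C(C)(C)C)C[C@H](O[Si](C)(C)C(C)(C)C)CC(=O)CC | intermediate
24 | C4–C18 (Z)-vinyl iodide ethyl ketone (I on C4, cis to C6) | I\C(C)=C/C[C@H](O[Si](C)(C)C(C)(C)C)C[C@@H](O[Si](C)(C)C(C)(C)C)C[C@H](O[Si](C)(C)C(C)(C)C)C[C@@H](O[Si](C)(C)C(C)(C)C)C[C@H](O[Si](C)(C)C(C)(C)C)CC(=O)CC | intermediate
25 | 1-bromo-5-chloropentane | ClCCCCCBr | starting material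
26 | 5-chloropentylmagnesium bromide | ClCCCCC[Mg]Br | intermediate
27 | bromomagnesium (2R)-1,8-dichlorooctan-2-olate | ClCCCCCC[C@@H](O[Mg]Br)CCl | intermediate
28 | (2R)-2-(6-chlorohexyl)oxirane (C30–C37) | ClCCCCCC[C@@H]1CO1 | intermediate
29 | lithium alkoxide from 5 and 28 (C31–OLi; C29 silyl dithiane) | ClCCCCCC[C@@H](O[Li])CC1(SCCCS1)[Si](C)(C)C(C)(C)C | intermediate
30 | C29 lithiodithiane after Brook shift (31-OTBS) | ClCCCCCC[C@@H](O[Si](C)(C)C(C)(C)C)CC1([Li])SCCCS1 | intermediate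
31 | chlorohydrin lithium alkoxide (C27–OLi; C26–Cl) | ClC[C@H](O[Li])CC1(SCCCS1)C[C@H](O[Si](C)(C)C(C)(C)C)CCCCCCCl | intermediate
32 | 2-[(2R)-2-(TBSO)-8-chlorooctyl]-2-{[(2R)-oxiran-2-yl]methyl}-1,3-dithiane (C26–C37; C26–C27 epoxide; C29 dithiane) | C1O[C@@H]1CC2(SCCCS2)C[C@H](O[Si](C)(C)C(C)(C)C)CCCCCCCl | intermediate
33 | 4,4-diethoxybut-1-ene (but-3-enal diethyl acetal) | C=CCC(OCC)OCC | starting material
34 | rac-2-(2,2-diethoxyethyl)oxirane | CCOC(OCC)CC1CO1 | intermediate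
35 | (2S)-2-(2,2-diethoxyethyl)oxirane (C21–C24) | CCOC(OCC)C[C@H]1CO1 | intermediate
36 | lithium alkoxide from 5 and 32 (C27–OLi; C25 silyl dithiane) | CC(C)(C)[Si](C)(C)C1(SCCCS1)C[C@H](O[Li])CC2(SCCCS2)C[C@H](O[Si](C)(C)C(C)(C)C)CCCCCCCl | intermediate
37 | C25 lithiodithiane after Brook shift (27-OTBS) | [Li]C1(SCCCS1)C[C@H](O[Si](C)(C)C(C)(C)C)CC2(SCCCS2)C[C@H](O[Si](C)(C)C(C)(C)C)CCCCCCCl | intermediate
38 | C23 lithium alkoxide of the C21–C37 chain | CCOC(OCC)C[C@H](O[Li])CC1(SCCCS1)C[C@H](O[Si](C)(C)C(C)(C)C)CC2(SCCCS2)C[C@H](O[Si](C)(C)C(C)(C)C)CCCCCCCl | intermediate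
39 | C21–C37 bis-dithiane: C21 diethyl acetal, 23,27,31-tris-OTBS (as in 66), dithianes at C25 and C29, C37 chloride | CCOC(OCC)C[C@H](O[Si](C)(C)C(C)(C)C)CC1(SCCCS1)C[C@H](O[Si](C)(C)C(C)(C)C)CC2(SCCCS2)C[C@H](O[Si](C)(C)C(C)(C)C)CCCCCCCl | intermediate
40 | C21–C37 acetal chloride, 23,27,31-tris-OTBS | CCOC(OCC)C[C@H](O[Si](C)(C)C(C)(C)C)CCC[C@H](O[Si](C)(C)C(C)(C)C)CCC[C@H](O[Si](C)(C)C(C)(C)C)CCCCCCCl | intermediate
41 | C21–C37 acetal iodide | CCOC(OCC)C[C@H](O[Si](C)(C)C(C)(C)C)CCC[C@H](O[Si](C)(C)C(C)(C)C)CCC[C@H](O[Si](C)(C)C(C)(C)C)CCCCCCI | intermediate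
42 | C21 aldehyde, 23,27,31-tris-OTBS, C37 iodide | O=CC[C@H](O[Si](C)(C)C(C)(C)C)CCC[C@H](O[Si](C)(C)C(C)(C)C)CCC[C@H](O[Si](C)(C)C(C)(C)C)CCCCCCI | intermediate
43 | ethyl (Z)-2-methyl-2-enoate C19–C37 (ester carbon C19, cis to C22) | CCOC(=O)/C(C)=C\C[C@H](O[Si](C)(C)C(C)(C)C)CCC[C@H](O[Si](C)(C)C(C)(C)C)CCC[C@H](O[Si](C)(C)C(C)(C)C)CCCCCCI | intermediate
44 | (Z)-allylic alcohol C19–C37 | OC/C(C)=C\C[C@H](O[Si](C)(C)C(C)(C)C)CCC[C@H](O[Si](C)(C)C(C)(C)C)CCC[C@H](O[Si](C)(C)C(C)(C)C)CCCCCCI | intermediate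
45 | (Z)-2-methyl-enal C19–C37 (C37 iodide) | O=C/C(C)=C\C[C@H](O[Si](C)(C)C(C)(C)C)CCC[C@H](O[Si](C)(C)C(C)(C)C)CCC[C@H](O[Si](C)(C)C(C)(C)C)CCCCCCI | intermediate
46 | 6-bromohex-1-ene | C=CCCCCBr | starting material
47 | (R)-propylene oxide | C[C@@H]1CO1 | starting material
48 | hex-5-enylmagnesium bromide | C=CCCCC[Mg]Br | intermediate
49 | (2R)-non-8-en-2-ol | C=CCCCCC[C@@H](C)O | intermediate
50 | (2R)-2-(tert-butyldimethylsilyloxy)non-8-ene | C=CCCCCC[C@@H](C)O[Si](C)(C)C(C)(C)C | intermediate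
51 | (7R)-7-(tert-butyldimethylsilyloxy)octanal (C43–C50) | O=CCCCCC[C@@H](C)O[Si](C)(C)C(C)(C)C | intermediate
52 | (3R,4R,10R)-10-(TBSO)-3-methylundec-1-en-4-ol (C40–C50) | C=C[C@@H](C)[C@H](O)CCCCC[C@@H](C)O[Si](C)(C)C(C)(C)C | intermediate
53 | (3R,4R,10R)-10-(TBSO)-3-methyl-4-(TIPSO)undec-1-ene | C=C[C@@H](C)[C@H](O[Si](C(C)C)(C(C)C)C(C)C)CCCCC[C@@H](C)O[Si](C)(C)C(C)(C)C | intermediate
54 | (2R)-2-[(2R,3R,9R)-9-(TBSO)-3-(TIPSO)decan-2-yl]oxirane (C40–C41 epoxide) | C1O[C@@H]1[C@@H](C)[C@H](O[Si](C(C)C)(C(C)C)C(C)C)CCCCC[C@@H](C)O[Si](C)(C)C(C)(C)C | intermediate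
55 | (4S,5R,6R,12R)-12-(TBSO)-5-methyl-6-(TIPSO)tridec-1-yn-4-ol (C38–C50; 41-OH) | C#CC[C@H](O)[C@@H](C)[C@H](O[Si](C(C)C)(C(C)C)C(C)C)CCCCC[C@@H](C)O[Si](C)(C)C(C)(C)C | intermediate
56 | (Z)-enol diisopinocampheylborinate of 24 (C17 O–B; C17=C18) | I\C(C)=C/C[C@H](O[Si](C)(C)C(C)(C)C)C[C@@H](O[Si](C)(C)C(C)(C)C)C[C@H](O[Si](C)(C)C(C)(C)C)C[C@@H](O[Si](C)(C)C(C)(C)C)C[C@H](O[Si](C)(C)C(C)(C)C)C/C(OB([C@@H]1C[C@@H]2C[C@H]([C@H]1C)C2(C)C)[C@@H]1C[C@@H]2C[C@H]([C@H]1C)C2(C)C)=C/C | intermediate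
57 | C4–C37 syn-aldol adduct: C17 ketone, 18-Me and 19-OH as in 66, octakis-TBS, vinyl iodide (C4), alkyl iodide (C37) | I\C(C)=C/C[C@H](O[Si](C)(C)C(C)(C)C)C[C@@H](O[Si](C)(C)C(C)(C)C)C[C@H](O[Si](C)(C)C(C)(C)C)C[C@@H](O[Si](C)(C)C(C)(C)C)C[C@H](O[Si](C)(C)C(C)(C)C)CC(=O)[C@@H](C)[C@H](O)/C(C)=C\C[C@H](O[Si](C)(C)C(C)(C)C)CCC[C@H](O[Si](C)(C)C(C)(C)C)CCC[C@H](O[Si](C)(C)C(C)(C)C)CCCCCCI | intermediate
58 | C4–C37 17,19-diol (C17–C19 as in 66) | I\C(C)=C/C[C@H](O[Si](C)(C)C(C)(C)C)C[C@@H](O[Si](C)(C)C(C)(C)C)C[C@H](O[Si](C)(C)C(C)(C)C)C[C@@H](O[Si](C)(C)C(C)(C)C)C[C@H](O[Si](C)(C)C(C)(C)C)C[C@@H](O)[C@@H](C)[C@H](O)/C(C)=C\C[C@H](O[Si](C)(C)C(C)(C)C)CCC[C@H](O[Si](C)(C)C(C)(C)C)CCC[C@H](O[Si](C)(C)C(C)(C)C)CCCCCCI | intermediate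
59 | C4–C37 decakis-TBS bis-iodide | I\C(C)=C/C[C@H](O[Si](C)(C)C(C)(C)C)C[C@@H](O[Si](C)(C)C(C)(C)C)C[C@H](O[Si](C)(C)C(C)(C)C)C[C@@H](O[Si](C)(C)C(C)(C)C)C[C@H](O[Si](C)(C)C(C)(C)C)C[C@@H](O[Si](C)(C)C(C)(C)C)[C@@H](C)[C@H](O[Si](C)(C)C(C)(C)C)/C(C)=C\C[C@H](O[Si](C)(C)C(C)(C)C)CCC[C@H](O[Si](C)(C)C(C)(C)C)CCC[C@H](O[Si](C)(C)C(C)(C)C)CCCCCCI | intermediate
60 | dilithio derivative of 55 (lithium acetylide, lithium alkoxide) | [Li]C#CC[C@H](O[Li])[C@@H](C)[C@H](O[Si](C(C)C)(C(C)C)C(C)C)CCCCC[C@@H](C)O[Si](C)(C)C(C)(C)C | intermediate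
61 | C4–C50 seco alcohol: free 41-OH, C4 (Z)-vinyl iodide, C38≡C39, eleven OTBS, 43-OTIPS | I\C(C)=C/C[C@H](O[Si](C)(C)C(C)(C)C)C[C@@H](O[Si](C)(C)C(C)(C)C)C[C@H](O[Si](C)(C)C(C)(C)C)C[C@@H](O[Si](C)(C)C(C)(C)C)C[C@H](O[Si](C)(C)C(C)(C)C)C[C@@H](O[Si](C)(C)C(C)(C)C)[C@@H](C)[C@H](O[Si](C)(C)C(C)(C)C)/C(C)=C\C[C@H](O[Si](C)(C)C(C)(C)C)CCC[C@H](O[Si](C)(C)C(C)(C)C)CCC[C@H](O[Si](C)(C)C(C)(C)C)CCCCCCC#CC[C@H](O)[C@@H](C)[C@H](O[Si](C(C)C)(C(C)C)C(C)C)CCCCC[C@@H](C)O[Si](C)(C)C(C)(C)C | intermediate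
62 | seco acid: C1 carboxylic acid, C2≡C3, (4Z)-C4=C5, free 41-OH | OC(=O)C#C\C(C)=C/C[C@H](O[Si](C)(C)C(C)(C)C)C[C@@H](O[Si](C)(C)C(C)(C)C)C[C@H](O[Si](C)(C)C(C)(C)C)C[C@@H](O[Si](C)(C)C(C)(C)C)C[C@H](O[Si](C)(C)C(C)(C)C)C[C@@H](O[Si](C)(C)C(C)(C)C)[C@@H](C)[C@H](O[Si](C)(C)C(C)(C)C)/C(C)=C\C[C@H](O[Si](C)(C)C(C)(C)C)CCC[C@H](O[Si](C)(C)C(C)(C)C)CCC[C@H](O[Si](C)(C)C(C)(C)C)CCCCCCC#CC[C@H](O)[C@@H](C)[C@H](O[Si](C(C)C)(C(C)C)C(C)C)CCCCC[C@@H](C)O[Si](C)(C)C(C)(C)C | intermediate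
63 | mixed anhydride of 62 with 2,4,6-trichlorobenzoic acid | Clc1cc(Cl)c(C(=O)OC(=O)C#C\C(C)=C/C[C@H](O[Si](C)(C)C(C)(C)C)C[C@@H](O[Si](C)(C)C(C)(C)C)C[C@H](O[Si](C)(C)C(C)(C)C)C[C@@H](O[Si](C)(C)C(C)(C)C)C[C@H](O[Si](C)(C)C(C)(C)C)C[C@@H](O[Si](C)(C)C(C)(C)C)[C@@H](C)[C@H](O[Si](C)(C)C(C)(C)C)/C(C)=C\C[C@H](O[Si](C)(C)C(C)(C)C)CCC[C@H](O[Si](C)(C)C(C)(C)C)CCC[C@H](O[Si](C)(C)C(C)(C)C)CCCCCCC#CC[C@H](O)[C@@H](C)[C@H](O[Si](C(C)C)(C(C)C)C(C)C)CCCCC[C@@H](C)O[Si](C)(C)C(C)(C)C)c(Cl)c1 | intermediate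
64 | 42-membered macrolactone with C2≡C3 and C38≡C39, fully silylated | CC1=C/C[C@H](O[Si](C)(C)C(C)(C)C)C[C@@H](O[Si](C)(C)C(C)(C)C)C[C@H](O[Si](C)(C)C(C)(C)C)C[C@@H](O[Si](C)(C)C(C)(C)C)C[C@H](O[Si](C)(C)C(C)(C)C)C[C@@H](O[Si](C)(C)C(C)(C)C)[C@@H](C)[C@H](O[Si](C)(C)C(C)(C)C)/C(C)=C\C[C@H](O[Si](C)(C)C(C)(C)C)CCC[C@H](O[Si](C)(C)C(C)(C)C)CCC[C@H](O[Si](C)(C)C(C)(C)C)CCCCCCC#CC[C@@H]([C@@H](C)[C@H](O[Si](C(C)C)(C(C)C)C(C)C)CCCCC[C@@H](C)O[Si](C)(C)C(C)(C)C)OC(=O)C#C\1 | intermediate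
65 | silylated macrolide (2Z,4Z,20Z,38Z; eleven TBS ethers, 43-OTIPS) | CC1=C/C[C@H](O[Si](C)(C)C(C)(C)C)C[C@@H](O[Si](C)(C)C(C)(C)C)C[C@H](O[Si](C)(C)C(C)(C)C)C[C@@H](O[Si](C)(C)C(C)(C)C)C[C@H](O[Si](C)(C)C(C)(C)C)C[C@@H](O[Si](C)(C)C(C)(C)C)[C@@H](C)[C@H](O[Si](C)(C)C(C)(C)C)/C(C)=C\C[C@H](O[Si](C)(C)C(C)(C)C)CCC[C@H](O[Si](C)(C)C(C)(C)C)CCC[C@H](O[Si](C)(C)C(C)(C)C)CCCCCC/C=C\C[C@@H]([C@@H](C)[C@H](O[Si](C(C)C)(C(C)C)C(C)C)CCCCC[C@@H](C)O[Si](C)(C)C(C)(C)C)OC(=O)/C=C\1 | intermediate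
66 | CNP0392687.2: 42-membered (2Z,4Z,20Z,38Z)-macrolide, 4,18,20-trimethyl, 7,9,11,13,15,17,19,23,27,31-decahydroxy, C41 bearing (2S,3R,9R)-3,9-dihydroxydecan-2-yl; 7S,9R,11S,13R,15S,17R,18R,19S,23R,27R,31R,41S | CC1=C/C[C@H](O)C[C@@H](O)C[C@H](O)C[C@@H](O)C[C@H](O)C[C@@H](O)[C@@H](C)[C@H](O)/C(C)=C\C[C@H](O)CCC[C@H](O)CCC[C@H](O)CCCCCC/C=C\C[C@@H]([C@@H](C)[C@H](O)CCCCC[C@@H](C)O)OC(=O)/C=C\1 | target

## Step count and risks

Total: 36 steps. Longest linear sequence: 17 steps (13–21, then 29–36).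

Three steps most likely to fail:

1. **Step 27 (the new epoxidation).** Risk: low conversion, or insufficient catalyst control next to the C42 stereocentre. Known-chemistry fallback, setting out from alkene 53: mCPBA (CH2Cl2, 0 °C) gives a roughly 1:1 mixture of 54 and its C41 epimer, the (2S)-oxirane F1. Jacobsen hydrolytic kinetic resolution with (R,R)-(salen)Co(OAc) and H2O (0.55 equiv) then hydrolyses F1 to the 40,41-diol F2 and leaves 54 (at most 50 %), where the route is rejoined.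

2. **Step 33 (Sonogashira coupling with free propiolic acid on a hindered trisubstituted alkenyl iodide).** Risk: decarboxylation or sluggish coupling. Fallback, setting out from 61: Sonogashira coupling with trimethylsilylacetylene (PdCl2(PPh3)2, CuI, Et3N) gives the silyl enyne F3. K2CO3/MeOH gives the terminal enyne F4. Treatment with n-BuLi (2.2 equiv, THF, −78 °C) and then CO2 carboxylates the acetylide and returns seco acid 62.

3. **Step 34 (42-membered ring closure through an activated 2-ynoyl species).** Risk: DMAP addition to the ynoate, or oligomerisation. Fallback: form the alkyl–oxygen bond instead, with inversion, by Mitsunobu macrolactonization, which suits acidic 2-ynoic acids. Setting out from alkene 53, prepare the C41-epimeric epoxide F1 (enantiomeric titanium catalyst, or mCPBA followed by resolution with (S,S)-(salen)Co(OAc)). Open it with LiC≡CH·H2NCH2CH2NH2 to the 41-epi alkynol F5, alkylate iodide 59 with its dianion to the 41-epi seco alcohol F6, and couple with propiolic acid to the 41-epi seco acid F7. Cyclise F7 with PPh3 and diisopropyl azodicarboxylate (toluene, high dilution): SN2 attack of the carboxylate on the C41 oxyphosphonium inverts C41 and gives macrolactone 64, where the route is rejoined.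

The step-29 aldol (reagent-controlled, expected about 9:1) is the next most exposed step; the minor diastereomer would be removed at diol 58.

## Further compounds

F1 | step 27 | (2S)-2-[(2R,3R,9R)-9-(TBSO)-3-(TIPSO)decan-2-yl]oxirane (C41 epimer of 54) | C1O[C@H]1[C@@H](C)[C@H](O[Si](C(C)C)(C(C)C)C(C)C)CCCCC[C@@H](C)O[Si](C)(C)C(C)(C)C
F2 | step 27 | 40,41-diol from hydrolysis of F1 (C41 configuration of F1 retained) | OC[C@@H](O)[C@@H](C)[C@H](O[Si](C(C)C)(C(C)C)C(C)C)CCCCC[C@@H](C)O[Si](C)(C)C(C)(C)C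
F3 | step 33 | trimethylsilyl enyne: 61 with C4–C≡C–SiMe3 in place of C4–I | C[Si](C)(C)C#C\C(C)=C/C[C@H](O[Si](C)(C)C(C)(C)C)C[C@@H](O[Si](C)(C)C(C)(C)C)C[C@H](O[Si](C)(C)C(C)(C)C)C[C@@H](O[Si](C)(C)C(C)(C)C)C[C@H](O[Si](C)(C)C(C)(C)C)C[C@@H](O[Si](C)(C)C(C)(C)C)[C@@H](C)[C@H](O[Si](C)(C)C(C)(C)C)/C(C)=C\C[C@H](O[Si](C)(C)C(C)(C)C)CCC[C@H](O[Si](C)(C)C(C)(C)C)CCC[C@H](O[Si](C)(C)C(C)(C)C)CCCCCCC#CC[C@H](O)[C@@H](C)[C@H](O[Si](C(C)C)(C(C)C)C(C)C)CCCCC[C@@H](C)O[Si](C)(C)C(C)(C)C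
F4 | step 33 | terminal enyne: 61 with C4–C≡CH in place of C4–I | C#C\C(C)=C/C[C@H](O[Si](C)(C)C(C)(C)C)C[C@@H](O[Si](C)(C)C(C)(C)C)C[C@H](O[Si](C)(C)C(C)(C)C)C[C@@H](O[Si](C)(C)C(C)(C)C)C[C@H](O[Si](C)(C)C(C)(C)C)C[C@@H](O[Si](C)(C)C(C)(C)C)[C@@H](C)[C@H](O[Si](C)(C)C(C)(C)C)/C(C)=C\C[C@H](O[Si](C)(C)C(C)(C)C)CCC[C@H](O[Si](C)(C)C(C)(C)C)CCC[C@H](O[Si](C)(C)C(C)(C)C)CCCCCCC#CC[C@H](O)[C@@H](C)[C@H](O[Si](C(C)C)(C(C)C)C(C)C)CCCCC[C@@H](C)O[Si](C)(C)C(C)(C)C
F5 | step 34 | 41-epi alkynol (C41 epimer of 55) | C#CC[C@@H](O)[C@@H](C)[C@H](O[Si](C(C)C)(C(C)C)C(C)C)CCCCC[C@@H](C)O[Si](C)(C)C(C)(C)C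
F6 | step 34 | 41-epi seco alcohol (C41 epimer of 61) | I\C(C)=C/C[C@H](O[Si](C)(C)C(C)(C)C)C[C@@H](O[Si](C)(C)C(C)(C)C)C[C@H](O[Si](C)(C)C(C)(C)C)C[C@@H](O[Si](C)(C)C(C)(C)C)C[C@H](O[Si](C)(C)C(C)(C)C)C[C@@H](O[Si](C)(C)C(C)(C)C)[C@@H](C)[C@H](O[Si](C)(C)C(C)(C)C)/C(C)=C\C[C@H](O[Si](C)(C)C(C)(C)C)CCC[C@H](O[Si](C)(C)C(C)(C)C)CCC[C@H](O[Si](C)(C)C(C)(C)C)CCCCCCC#CC[C@@H](O)[C@@H](C)[C@H](O[Si](C(C)C)(C(C)C)C(C)C)CCCCC[C@@H](C)O[Si](C)(C)C(C)(C)C
F7 | step 34 | 41-epi seco acid (C41 epimer of 62) | OC(=O)C#C\C(C)=C/C[C@H](O[Si](C)(C)C(C)(C)C)C[C@@H](O[Si](C)(C)C(C)(C)C)C[C@H](O[Si](C)(C)C(C)(C)C)C[C@@H](O[Si](C)(C)C(C)(C)C)C[C@H](O[Si](C)(C)C(C)(C)C)C[C@@H](O[Si](C)(C)C(C)(C)C)[C@@H](C)[C@H](O[Si](C)(C)C(C)(C)C)/C(C)=C\C[C@H](O[Si](C)(C)C(C)(C)C)CCC[C@H](O[Si](C)(C)C(C)(C)C)CCC[C@H](O[Si](C)(C)C(C)(C)C)CCCCCCC#CC[C@@H](O)[C@@H](C)[C@H](O[Si](C(C)C)(C(C)C)C(C)C)CCCCC[C@@H](C)O[Si](C)(C)C(C)(C)C
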